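## The problem

The target 19 is two benzenoid units joined by a diaryl ether. One is a 6-hydroxy-3-pentylisocoumarin that carries the ether oxygen at C8. The other, ring B, is an olivetolic-acid pattern; its locants here are C1' (ether carbon), C2' (OH), C3' (H), C4' (OH), C5' (CO2H) and C6' (pentyl). There is no stereocentre, so the whole difficulty lies in connectivity and functional-group tolerance. The ether is ortho-substituted on both sides of both rings: C1' lies between the C2' hydroxyl and the C6' pentyl group, and C8 sits peri to the lactone carbonyl C1. Joining two finished arenes would therefore be a doubly hindered aryl–oxygen coupling onto an electron-rich ring. Three groups limit the reagents: the enol lactone of the isocoumarin is opened by hydroxide and alkoxides, the ring B β-resorcylic acid loses CO2 in hot or strongly protic acid, and the phenols must be told apart at the moment the ether is made. Ring B is hexasubstituted, so building it by successive substitution of a benzene would be long. The enabling feature is that C6'–C1'–C2'–C3'–C4'–C5' reads as a folded tetraketide: C6', C2' and C4' are carbonyl carbons, C5' is the carboxyl-bearing methylene, and C1' is the one carbon between two ketones. The aryloxy group can therefore be placed on an sp3 carbon before ring B exists, and ring B can then be closed around it by an aldol condensation between C5' and C6'.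

## Retrosynthesis

**19 from 18.** No skeletal bond is cut. The last operation removes the methyl group on the isocoumarin C6 oxygen and the isopropylidene group that ties the C4' oxygen to the C5' carboxyl in benzodioxinone 18. An ordinary ester on ring B would need saponification, which opens the isocoumarin lactone. The acetonide and the methyl ether both fall to one boron halide, and the carboxylic acid stays masked until the final flask. The forward step must cleave both without decarboxylating ring B.

**18 from 16.** The C5'–C6' bond of ring B is cut. This opens ring B to the chain of 16, in which a 2,2-dimethyl-1,3-dioxin-4-one holds C4', C5' and the carboxyl carbon as a masked β-keto acid, and C2' and C6' are ketones flanking the aryloxy-bearing C1'. A cut at the ether would return to the hindered aryl–oxygen coupling; any other ring B bond would need an oxidation later. Here the chain already has the oxidation level of the arene, so the forward reaction is only aldol addition, loss of water and enolization. It must be run with a base mild enough to spare the lactone.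

**16 from 15 and 8.** The C1'–O bond is cut at the sp3 carbon. Diazo diketone 15 and isocoumarin phenol 8 are of similar size, so the route is convergent here. Carbenoid O–H insertion is chosen over displacement of an α-halide by the phenoxide because it runs without base, and base would start the aromatization of the chain too early. The 6-O-methyl group of 8 leaves only the 8-hydroxyl to react.

**15 from 14, 12, 9, 10 and 2.** The diazo group comes by diazo transfer to the 1,3-diketone of 14. The C–C bond between the nonyl C3 and C4 of 14 is cut to keto-dioxinone 12 and Weinreb amide 2 (from hexanoyl chloride 1). The bond between the side-chain CH2 and the ketone of 12 is cut to the commercial dioxinone 9 and acetyl chloride 10. Both forward steps are enolate acylations of a kind well established for dioxinones.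

**8 from 7, 6, 4, 3 and 2.** The peri methyl ether of 7 is cleaved selectively to give 8. The lactone C–O bond of 7 is cut to keto ester 6. The benzylic C–C bond of 6 is cut to the laterally lithiated toluate 4 and the same amide 2. Compound 4 is the dimethyl ether of methyl orsellinate 3. Amide 2 thus supplies both pentyl chains of the target.

## Roads not taken

**Alternative 1:** Ring A would be built instead of ring B, by cutting C8–C8a and C4a–C5. A ring B phenol, methyl 3-hydroxy-4,6-dimethoxy-2-pentylbenzoate A1, would be turned into the 1-aryloxy-3-silyloxycyclohexa-1,3-diene A2. Diels–Alder addition of methyl deca-2,4-diynoate A3 at its ester-bearing triple bond, followed by Alder–Rickert loss of the two-carbon bridge on heating, would give benzoate A4. Its heptynyl and ester groups are placed for a 6-endo lactonization to the 3-pentylisocoumarin.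
- Merits: the key step is a thermal pericyclic sequence with regiochemistry fixed by the donor and acceptor groups, and it needs no diazo compound and no base-sensitive chain. In robustness of the key step this road is stronger than the chosen one.
- Weak points: A1 is itself a pentasubstituted benzene that needs its own synthesis, so the ring B problem is postponed. The hindered phenol of A1 must be forced into a vinylogous ester. The two triple bonds of A3 must be told apart at high temperature. The end game must hydrolyse a hindered ring B methyl ester next to an isocoumarin lactone.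
- Against it, the chosen plan makes ring B with all six substituents in one ring closure from acyclic pieces, and carries the carboxyl in a form that a Lewis acid removes.

**Alternative 2:** Three bonds of ring A would be cut (C6–C7, C8–C8a, C5–C6). Photochemical Wolff rearrangement of diazo keto ester A5 would give a vinylketene that adds the ethynyl ether A6 of phenol A1. Ring opening of the cyclobutenone and 6-electron electrocyclization would give phenol A7.
- Merits: ring A arrives fully substituted with its C6 hydroxyl free, so that oxygen needs no protecting group. This is an advantage over the chosen plan, which must cleave a methyl ether in the last step.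
- Weak points: an aryl ethynyl ether of a doubly ortho-substituted, electron-rich phenol must be made with strong base and is fragile. A1 is again required. A ketal removal, a lactonization and an ester hydrolysis follow the key step.
- Against it, the chosen plan needs no separate ring B synthesis and fewer operations after its key step.

**Alternative 3:** Ring B would be cut at C5'–C6' and C3'–C4'. Alkoxide-mediated Michael addition of dimethyl malonate A9 to the α-aryloxy enone A8, then Claisen closure, would give cyclohexanedione ester A10.
- Merits: this is classical, inexpensive chemistry with strong precedent for the ring formation, and the ether also rides on a non-aromatic carbon. On cost and on precedent for the ring-forming step it is better than the chosen plan.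
- Weak points: A10 is two hydrogens short of the arene. The dehydrogenation must be done on a β-keto ester that tends to lose its carboxyl and on an electron-rich aryl ether. The isocoumarin must then be grown from the aryl bromide, and a ring B ester must be hydrolysed near the lactone.
- Against it, the chosen plan starts from a chain already at the aromatic oxidation level, so ring B forms by dehydration alone with the isocoumarin in place.

Key step: step 10

## Route

Remark: 19 has no stereocentre; the three stereocentres of the transient aldol adduct 17 vanish on aromatization, so no descriptor is needed.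

Step 1
Reactants: 1 hexanoyl chloride
Product: 2 N-methoxy-N-methylhexanamide
Conditions: MeNHOMe·HCl, Et3N, CH2Cl2, 0 °C to rt
Reagents that add atoms: N,O-dimethylhydroxylamine hydrochloride, CNOC.Cl
Why: N-acylation of the hydroxylamine by the acid chloride gives the Weinreb amide; it serves as the acyl donor in steps 3 and 7.

Step 2
Reactants: 3 methyl 2,4-dihydroxy-6-methylbenzoate (methyl orsellinate)
Product: 4 methyl 2,4-dimethoxy-6-methylbenzoate
Conditions: MeI (excess), K2CO3, acetone, reflux
Reagents that add atoms: iodomethane, CI
Why: Williamson O-methylation of both phenols; the chelated 2-hydroxyl reacts more slowly, so excess reagent and heat are used.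

Step 3
Reactants: 4 methyl 2,4-dimethoxy-6-methylbenzoate; 2 N-methoxy-N-methylhexanamide
Product: 6 methyl 2,4-dimethoxy-6-(2-oxoheptyl)benzoate, via benzylic lithium species 5 (not isolated)
Conditions: LiN(iPr)2, THF, −78 °C; then 2, −78 to 0 °C; aq. NH4Cl
Reagents that add atoms: none
Why: Lateral lithiation of the o-toluate gives the ester-stabilized benzylic anion, which is acylated by the Weinreb amide; the chelated tetrahedral intermediate prevents over-addition and proton exchange with the product ketone.

Step 4
Reactants: 6 methyl 2,4-dimethoxy-6-(2-oxoheptyl)benzoate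
Product: 7 6,8-dimethoxy-3-pentyl-1H-isochromen-1-one
Conditions: TsOH·H2O (cat.), toluene, reflux, MeOH distilled off
Reagents that add atoms: none
Why: Acid-catalysed enol lactonization: the arene-conjugated enol of the benzylic ketone closes on the activated ester with loss of methanol to give the isocoumarin; acid is used because base would divert the keto ester into a Claisen closure to a naphthalenediol.

Step 5
Reactants: 7 6,8-dimethoxy-3-pentyl-1H-isochromen-1-one
Product: 8 8-hydroxy-6-methoxy-3-pentyl-1H-isochromen-1-one
Conditions: BCl3, CH2Cl2, −78 to 0 °C; then H2O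
Reagents that add atoms: none
Why: Chelation-directed demethylation: BCl3 bridges the lactone carbonyl and the peri 8-methoxy oxygen and cleaves only that ether, leaving the 6-methoxy group as the protecting group.

Step 6
Reactants: 9 2,2,6-trimethyl-4H-1,3-dioxin-4-one; 10 acetyl chloride
Product: 12 2,2-dimethyl-6-(2-oxopropyl)-4H-1,3-dioxin-4-one, via lithium dienolate 11 (not isolated)
Conditions: LiN(SiMe3)2, THF, −78 °C; then 10 (0.5 equiv), −78 °C; aq. NH4Cl
Reagents that add atoms: none
Why: Vinylogous deprotonation of the dioxinone methyl group and Claisen-type C-acylation at that γ-carbon; two equivalents of dienolate are used because the keto-dioxinone formed is more acidic than 9.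

Step 7
Reactants: 12 2,2-dimethyl-6-(2-oxopropyl)-4H-1,3-dioxin-4-one; 2 N-methoxy-N-methylhexanamide
Product: 14 6-(2,4-dioxononyl)-2,2-dimethyl-4H-1,3-dioxin-4-one, via dilithium dienolate 13 (not isolated)
Conditions: LiN(iPr)2 (2.1 equiv), THF, −78 °C; then 2, −78 to −40 °C; cold dilute HCl
Reagents that add atoms: none
Why: The second deprotonation takes place at the methyl ketone, and the dianion is acylated at this terminal, most nucleophilic carbon (Claisen condensation with a Weinreb amide), which is the established way to diketo-dioxinones; the cold acidic quench releases the diketone without exposing it to base.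

Step 8
Reactants: 14 6-(2,4-dioxononyl)-2,2-dimethyl-4H-1,3-dioxin-4-one
Product: 15 6-(3-diazo-2,4-dioxononyl)-2,2-dimethyl-4H-1,3-dioxin-4-one
Conditions: 4-AcNHC6H4SO2N3, Et3N, MeCN, 0 °C, short reaction time
Reagents that add atoms: 4-acetamidobenzenesulfonyl azide, CC(=O)Nc1ccc(cc1)S(=O)(=O)N=[N+]=[N-]
Why: Regitz diazo transfer to the most acidic C–H, the carbon between the two ketones; this site reacts as its ammonium enolate, a form in which the C4 ketone is not electrophilic, so cycloaromatization should be held back during the short cold exposure to amine.

Step 9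
Reactants: 15 6-(3-diazo-2,4-dioxononyl)-2,2-dimethyl-4H-1,3-dioxin-4-one; 8 8-hydroxy-6-methoxy-3-pentyl-1H-isochromen-1-one
Product: 16 6-{3-[(6-methoxy-1-oxo-3-pentyl-1H-isochromen-8-yl)oxy]-2,4-dioxononyl}-2,2-dimethyl-4H-1,3-dioxin-4-one
Conditions: Rh2(OAc)4 (2 mol %), 8 (2 equiv), CH2Cl2, 40 °C, 15 added slowly
Reagents that add atoms: none
Why: Carbenoid O–H insertion: dirhodium tetraacetate releases N2 from the diazo diketone, the phenol oxygen adds to the carbenoid and a proton shift gives the ether under neutral conditions that spare lactone and chain. Excess phenol and slow addition favour this over 1,5 C–H insertion into the pentyl chain, and the 6-methoxy group leaves only the 8-hydroxyl to react.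

Step 10
Reactants: 16 6-{3-[(6-methoxy-1-oxo-3-pentyl-1H-isochromen-8-yl)oxy]-2,4-dioxononyl}-2,2-dimethyl-4H-1,3-dioxin-4-one
Product: 18 7-hydroxy-6-[(6-methoxy-1-oxo-3-pentyl-1H-isochromen-8-yl)oxy]-2,2-dimethyl-5-pentyl-4H-1,3-benzodioxin-4-one, via aldol adduct 17 (not isolated)
Conditions: Et3N, 4 Å molecular sieves, CH2Cl2, rt
Reagents that add atoms: none
Why: Triethylamine equilibrates the enol and enolate forms of the chain; in the form where the CH2 next to the dioxinone (future C3') is deprotonated to the extended dienolate and the pentyl ketone (future C6') is in its keto form, the dioxinone C5 (future C5') attacks that ketone to give hydroxy ketone 17. E1cB loss of water across C5'–C6' and enolization of the C2' ketone toward C1' then give the arene, with the dioxinone kept as the acetonide of the C4' oxygen and the carboxyl. The closest known reaction is the amine- or carbonate-induced cycloaromatization of 6-(2,4-dioxoalkyl)dioxinones to 7-hydroxybenzodioxinones, here applied to a chain that carries an aryloxy group between the ketones. Ring B closes in a 6-(enolexo)-exo-trig aldol. No stereocentre remains, since the three of 17 are lost on aromatization. The selectivity needed is C5'-to-C6' closure over other carbonyl condensations, and the substrate secures it: every other aldol pairing would give a four- or eight-membered ring, and only this one ends in an irreversible aromatization. Attack of the C1' enolate on the neighbouring lactone carbonyl would give a non-enolizable tricarbonyl that can revert, and the sieves remove the water that could otherwise make that path irreversible by deacylation. The C1' hydrogen is lost only in the final enolization, so the aryloxy group is carried into the arene intact.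

Step 11
Reactants: 18 7-hydroxy-6-[(6-methoxy-1-oxo-3-pentyl-1H-isochromen-8-yl)oxy]-2,2-dimethyl-5-pentyl-4H-1,3-benzodioxin-4-one
Product: 19 4,6-dihydroxy-3-[(6-hydroxy-1-oxo-3-pentyl-1H-isochromen-8-yl)oxy]-2-pentylbenzoic acid
Conditions: BBr3 (excess), CH2Cl2, −78 to 0 °C; then ice-water
Reagents that add atoms: none
Why: Lewis-acid ether cleavage: BBr3 opens the acylal-type isopropylidene group and demethylates the aryl methyl ether, while diaryl ether and enol lactone are inert to it. The salicylate stays bound to boron until the cold aqueous quench, which limits protodecarboxylation.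

## Compound list

1 | hexanoyl chloride | CCCCCC(=O)Cl | starting material
2 | N-methoxy-N-methylhexanamide | CCCCCC(=O)N(C)OC | intermediate
3 | methyl 2,4-dihydroxy-6-methylbenzoate (methyl orsellinate) | COC(=O)c1c(C)cc(O)cc1O | starting material
4 | methyl 2,4-dimethoxy-6-methylbenzoate | COC(=O)c1c(C)cc(OC)cc1OC | intermediate
5 | methyl 2-(lithiomethyl)-4,6-dimethoxybenzoate (not isolated) | [Li]Cc1cc(OC)cc(OC)c1C(=O)OC | intermediate
6 | methyl 2,4-dimethoxy-6-(2-oxoheptyl)benzoate | CCCCCC(=O)Cc1cc(OC)cc(OC)c1C(=O)OC | intermediate
7 | 6,8-dimethoxy-3-pentyl-1H-isochromen-1-one | CCCCCc1cc2cc(OC)cc(OC)c2c(=O)o1 | intermediate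
8 | 8-hydroxy-6-methoxy-3-pentyl-1H-isochromen-1-one | CCCCCc1cc2cc(OC)cc(O)c2c(=O)o1 | intermediate
9 | 2,2,6-trimethyl-4H-1,3-dioxin-4-one | CC1=CC(=O)OC(C)(C)O1 | starting material
10 | acetyl chloride | CC(=O)Cl | starting material
11 | lithium 2,2-dimethyl-6-methylidene-6H-1,3-dioxin-4-olate (dienolate of 9; not isolated) | C=C1C=C(O[Li])OC(C)(C)O1 | intermediate
12 | 2,2-dimethyl-6-(2-oxopropyl)-4H-1,3-dioxin-4-one | CC(=O)CC1=CC(=O)OC(C)(C)O1 | intermediate
13 | dilithium dienolate of 12 (not isolated) | C=C(O[Li])C=C1C=C(O[Li])OC(C)(C)O1 | intermediate
14 | 6-(2,4-dioxononyl)-2,2-dimethyl-4H-1,3-dioxin-4-one | CCCCCC(=O)CC(=O)CC1=CC(=O)OC(C)(C)O1 | intermediate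
15 | 6-(3-diazo-2,4-dioxononyl)-2,2-dimethyl-4H-1,3-dioxin-4-one | CCCCCC(=O)C(=[N+]=[N-])C(=O)CC1=CC(=O)OC(C)(C)O1 | intermediate
16 | 6-{3-[(6-methoxy-1-oxo-3-pentyl-1H-isochromen-8-yl)oxy]-2,4-dioxononyl}-2,2-dimethyl-4H-1,3-dioxin-4-one | CCCCCC(=O)C(Oc1cc(OC)cc2cc(CCCCC)oc(=O)c12)C(=O)CC1=CC(=O)OC(C)(C)O1 | intermediate
17 | 5-hydroxy-6-[(6-methoxy-1-oxo-3-pentyl-1H-isochromen-8-yl)oxy]-2,2-dimethyl-5-pentyl-4a,5-dihydro-4H-1,3-benzodioxine-4,7(6H)-dione (diastereomer mixture; not isolated) | CCCCCC1(O)C(Oc2cc(OC)cc3cc(CCCCC)oc(=O)c23)C(=O)C=C2OC(C)(C)OC(=O)C21 | intermediate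
18 | 7-hydroxy-6-[(6-methoxy-1-oxo-3-pentyl-1H-isochromen-8-yl)oxy]-2,2-dimethyl-5-pentyl-4H-1,3-benzodioxin-4-one | CCCCCc1c(Oc2cc(OC)cc3cc(CCCCC)oc(=O)c23)c(O)cc2OC(C)(C)OC(=O)c12 | intermediate
19 | 4,6-dihydroxy-3-[(6-hydroxy-1-oxo-3-pentyl-1H-isochromen-8-yl)oxy]-2-pentylbenzoic acid | CCCCCc1cc2cc(O)cc(Oc3c(O)cc(O)c(C(=O)O)c3CCCCC)c2c(=O)o1 | target

## Step count and uncertain steps

Total: 11 steps. Longest linear sequence: 7 steps (steps 1 or 2, then 3, 4, 5, 9, 10, 11).

**Step 10 (key step).** The base may hold the chain as the unreactive C1' enolate, the most acidic site, so that the aldol stalls. That enolate may also be diverted into acyl transfer with the peri lactone carbonyl, followed by cleavage of the chain. Both follow from the aryloxy-substituted diketone being a better acid and a poorer electrophile than the unsubstituted chains on which this aromatization is known. Fallback, setting out from 16: heating in toluene with tert-butanol expels acetone from the dioxinone, and the acylketene is trapped as tert-butyl 6-[(6-methoxy-1-oxo-3-pentyl-1H-isochromen-8-yl)oxy]-3,5,7-trioxododecanoate F1. Its β-keto ester carbon C2 is a far better aldol donor than the dioxinone carbon, and closes on the C7 ketone (the same C5'–C6' bond) with a weak base or on silica gel. This gives tert-butyl 4,6-dihydroxy-3-[(6-methoxy-1-oxo-3-pentyl-1H-isochromen-8-yl)oxy]-2-pentylbenzoate F2. BBr3 then removes the tert-butyl and methyl groups, and the route is rejoined at 19.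

**Step 9.** Capture of the carbenoid by the chelated, weakly nucleophilic peri phenol may be too slow, so that intramolecular 1,5 C–H insertion into the pentyl chain or Wolff rearrangement consumes the diazo compound. Fallback, setting out from 14: SO2Cl2 in CH2Cl2 chlorinates the diketone carbon without base to give 6-(3-chloro-2,4-dioxononyl)-2,2-dimethyl-4H-1,3-dioxin-4-one F3. Displacement of chloride by the potassium phenoxide of 8 (K2CO3, acetone), the classical route to 2-aryloxy-1,3-diketones, returns to the route at 16, which under these conditions may run on to 18. This detour also avoids the diazo transfer of step 8, where the amine could start the aromatization of 14 before the ether is in place.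

**Step 11.** Protodecarboxylation of the electron-rich resorcylic acid may occur during the hours that demethylation needs, or during the acidic quench. The cause is that cleaving a non-chelated aryl methyl ether needs far longer and warmer treatment than opening the acetonide. Fallback, setting out from 7: BBr3 cleaves both methyl ethers to 6,8-dihydroxy-3-pentyl-1H-isochromen-1-one F4. Benzyl bromide and K2CO3 alkylate only the non-chelated hydroxyl to give 6-(benzyloxy)-8-hydroxy-3-pentyl-1H-isochromen-1-one F5. Steps 9 and 10 are repeated with F5 and 15 to give the benzyl analogue of the chain, 6-{3-[(6-benzyloxy-1-oxo-3-pentyl-1H-isochromen-8-yl)oxy]-2,4-dioxononyl}-2,2-dimethyl-4H-1,3-dioxin-4-one F6, and then 6-[(6-benzyloxy-1-oxo-3-pentyl-1H-isochromen-8-yl)oxy]-7-hydroxy-2,2-dimethyl-5-pentyl-4H-1,3-benzodioxin-4-one F7. BCl3 with pentamethylbenzene at −78 °C removes benzyl ether and acetonide within minutes, and the route is rejoined at 19.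

**Step 7.** O-acylation or incomplete conversion of the dianion may occur, and the diketo-dioxinone may aromatize during work-up and chromatography. Fallback, setting out from 12 (through 13): aldol addition of the dianion to hexanal gives racemic 6-(4-hydroxy-2-oxononyl)-2,2-dimethyl-4H-1,3-dioxin-4-one F8, which cannot aromatize. Oxidation with Dess–Martin periodinane returns to the route at 14.

**Step 4.** Closure of the hindered, doubly ortho-substituted methyl ester may be slow, and the keto ester may self-condense during prolonged heating in acid. Fallback, setting out from 4 (through 5): the benzylic anion is carboxylated with CO2 to 2-[3,5-dimethoxy-2-(methoxycarbonyl)phenyl]acetic acid F9. Saponification with KOH gives 2-(carboxymethyl)-4,6-dimethoxybenzoic acid F10. Heating F10 with hexanoyl chloride 1 at about 200 °C, the classical homophthalic acid condensation, gives the 3-pentylisocoumarin with loss of CO2 and returns to the route at 7.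

## Further compounds

F1 | step 10 | tert-butyl 6-[(6-methoxy-1-oxo-3-pentyl-1H-isochromen-8-yl)oxy]-3,5,7-trioxododecanoate | CCCCCC(=O)C(Oc1cc(OC)cc2cc(CCCCC)oc(=O)c12)C(=O)CC(=O)CC(=O)OC(C)(C)C
F2 | step 10 | tert-butyl 4,6-dihydroxy-3-[(6-methoxy-1-oxo-3-pentyl-1H-isochromen-8-yl)oxy]-2-pentylbenzoate | CCCCCc1c(Oc2cc(OC)cc3cc(CCCCC)oc(=O)c23)c(O)cc(O)c1C(=O)OC(C)(C)C
F3 | step 9 | 6-(3-chloro-2,4-dioxononyl)-2,2-dimethyl-4H-1,3-dioxin-4-one | CCCCCC(=O)C(Cl)C(=O)CC1=CC(=O)OC(C)(C)O1
F4 | step 11 | 6,8-dihydroxy-3-pentyl-1H-isochromen-1-one | CCCCCc1cc2cc(O)cc(O)c2c(=O)o1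
F5 | step 11 | 6-(benzyloxy)-8-hydroxy-3-pentyl-1H-isochromen-1-one | CCCCCc1cc2cc(OCc3ccccc3)cc(O)c2c(=O)o1
F6 | step 11 | 6-{3-[(6-benzyloxy-1-oxo-3-pentyl-1H-isochromen-8-yl)oxy]-2,4-dioxononyl}-2,2-dimethyl-4H-1,3-dioxin-4-one | CCCCCC(=O)C(Oc1cc(OCc3ccccc3)cc2cc(CCCCC)oc(=O)c12)C(=O)CC1=CC(=O)OC(C)(C)O1
F7 | step 11 | 6-[(6-benzyloxy-1-oxo-3-pentyl-1H-isochromen-8-yl)oxy]-7-hydroxy-2,2-dimethyl-5-pentyl-4H-1,3-benzodioxin-4-one | CCCCCc1c(Oc2cc(OCc4ccccc4)cc3cc(CCCCC)oc(=O)c23)c(O)cc2OC(C)(C)OC(=O)c12
F8 | step 7 | 6-(4-hydroxy-2-oxononyl)-2,2-dimethyl-4H-1,3-dioxin-4-one (racemic) | CCCCCC(O)CC(=O)CC1=CC(=O)OC(C)(C)O1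
F9 | step 4 | 2-[3,5-dimethoxy-2-(methoxycarbonyl)phenyl]acetic acid | COC(=O)c1c(CC(=O)O)cc(OC)cc1OC
F10 | step 4 | 2-(carboxymethyl)-4,6-dimethoxybenzoic acid | OC(=O)Cc1cc(OC)cc(OC)c1C(=O)O
A1 | alternative 1 | methyl 3-hydroxy-4,6-dimethoxy-2-pentylbenzoate | CCCCCc1c(O)c(OC)cc(OC)c1C(=O)OC
A2 | alternative 1 | methyl 3-{[3-(tert-butyldimethylsilyloxy)cyclohexa-1,3-dien-1-yl]oxy}-4,6-dimethoxy-2-pentylbenzoate | CCCCCc1c(OC2=CC(O[Si](C)(C)C(C)(C)C)=CCC2)c(OC)cc(OC)c1C(=O)OC
A3 | alternative 1 | methyl deca-2,4-diynoate | CCCCCC#CC#CC(=O)OC
A4 | alternative 1 | methyl 3-[5-hydroxy-3-(hept-1-yn-1-yl)-2-(methoxycarbonyl)phenoxy]-4,6-dimethoxy-2-pentylbenzoate | CCCCCC#Cc1cc(O)cc(Oc2c(OC)cc(OC)c(C(=O)OC)c2CCCCC)c1C(=O)OC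
A5 | alternative 2 | ethyl 2-diazo-3-oxo-4-[(2-pentyl-1,3-dioxolan-2-yl)methyl]pent-4-enoate | CCOC(=O)C(=[N+]=[N-])C(=O)C(=C)CC1(CCCCC)OCCO1
A6 | alternative 2 | methyl 3-(ethynyloxy)-4,6-dimethoxy-2-pentylbenzoate | C#COc1c(OC)cc(OC)c(C(=O)OC)c1CCCCC
A7 | alternative 2 | ethyl 2-[4,6-dimethoxy-3-(methoxycarbonyl)-2-pentylphenoxy]-4-hydroxy-6-[(2-pentyl-1,3-dioxolan-2-yl)methyl]benzoate | CCOC(=O)c1c(Oc2c(OC)cc(OC)c(C(=O)OC)c2CCCCC)cc(O)cc1CC1(CCCCC)OCCO1
A8 | alternative 3 | methyl 2-bromo-4-methoxy-6-[(2-oxonon-3-en-3-yl)oxy]benzoate | CCCCCC=C(Oc1cc(OC)cc(Br)c1C(=O)OC)C(C)=O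
A9 | alternative 3 | dimethyl malonate | COC(=O)CC(=O)OC
A10 | alternative 3 | methyl 5-[3-bromo-5-methoxy-2-(methoxycarbonyl)phenoxy]-2,4-dioxo-6-pentylcyclohexane-1-carboxylate (diastereomer mixture) | CCCCCC1C(Oc2cc(OC)cc(Br)c2C(=O)OC)C(=O)CC(=O)C1C(=O)OC
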